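## Structural features

Icetexane numbering is used throughout. Ring A is C1–C2–C3–C4–C5–C10. Ring B is C5–C6–C7–C8–C9–C20–C10. Ring C is C8–C9–C11–C12–C13–C14. The lactone is C19–O–C6–C5–C4, C18 is the methyl group on C4, and the isopropyl group sits on C13.

- The target (1R,4S,5R) is a 6-7-6 carbocycle. Ring C is a 12-hydroxy-13-isopropyl-11,14-quinone.
- Ring B is a cycloheptatriene (C6=C7, C8=C9, C10=C20). Its only sp3 atom is C5.
- A γ-lactone is peri-fused across C4–C5–C6, so rings A, B and the lactone all meet at C5.
- The stereocentres are the quaternary C4 (C18 α, C19 β), its neighbour C5 (H α) and the allylic carbinol C1 (OH β, equatorial).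
- C4 and C5 are tied together by the cis ring fusion. C1 is remote (1,4 to C4).
- Three groups are fragile. The enol lactone O–C6=C7 is a vinylogous anhydride once ring C is a quinone. H5 is doubly allylic and vinylogously acidic. The hydroxyquinone is redox-active.
- The real difficulty is the vicinal C4/C5 pair inside three mutually fused rings, together with a seven-membered ring that must carry the enol lactone.
- The key step exploits this feature: C19–C4(C18)=C5–C6(=C7)–O is an α-methyl-γ-ylidenebutenolide, and the other four ring A atoms, C10–C1(O)–C2–C3, are a 2-oxydiene. Ring A is therefore a Diels–Alder ring laid onto the finished lactone, and ring B is merely the tether.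

## Logic of the disconnections

In one sentence: 16, a flat arene carrying a ylidenebutenolide arm and a silyloxydiene arm, is folded by one intramolecular Diels–Alder reaction that closes rings A and B together.

**23 ⇒ 22 ⇒ 21.** The cuts are O12–CH3, then the C11=O and C14=O groups back to aryl methyl ethers. The quinone is incompatible with hydride, Lewis acids and heat. Masking it as an arene lets all C–C chemistry run on a robust ring. The forward demand is that the oxidation spares the enol lactone and the allylic alcohol, and that the last ether cleavage is chemoselective for the single vinylogous ester.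

**21 ⇒ 20.** The cut is C1–H. C1 is the only stereocentre not tied into a ring fusion, and it is equatorial, so it can be relayed from C5. One stereocentre is thereby removed. The forward demand is 1,2-selective hydride delivery from the α face.

**20 ⇒ 18 (through 19).** The C10=C20 π bond is replaced by C10–H and C20–OSi. This returns C20 to sp3 and gives the route a sacrificial stereocentre that can steer the key step. The forward demand is a clean β-elimination that erases C10 and C20 without touching H5.

**18 ⇒ 16 (through 17).** The cuts are C5–C10 and C3–C4. These are the two σ bonds of the cyclohexene retron C1=C2. Cutting them opens ring A and ring B together and removes C4, C5 and C10. The precursor has one stereocentre and no carbocycle other than the arene. There are three forward demands: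
- The aryl group must be cis to C5 across C6=C7.
- Reaction must occur at C4=C5 and not at C6=C7.
- Face control must come from C20.

**16 ⇒ 15 ⇒ 12 + 13.** The cuts are two O–Si bonds, then C10–C20. An aldol cut gives the four-carbon unit as a bought reagent and places the only catalyst-set stereocentre at a benzylic carbinol. The forward demand is facial control on a 2,6-disubstituted aryl aldehyde.

**12 ⇒ 11 + 6.** The cut is C9–C20. C9 is the last free arene position, so no regiochemical choice exists. The forward demand is that the electrophile attacks the arene and not C7.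

**11 ⇒ 7 + 8.** The cut is C6=C7. This vinylogous aldol condensation delivers C4, C5, C6, C18 and C19, and the complete enol lactone, in one operation from a five-carbon lactone. The geometry obtained is not critical, because it is equilibrated later.

**7 ⇒ 5 + 6; 5 ⇒ 4 ⇒ 1 + 2.** The cuts are C7–C8 and C13–C15. Directed metalation places the isopropyl carbon between two methoxy groups. Electrophilic substitution then goes para to O12, which is C8.

## Other disconnections considered

**Alternative 1:** (the first that comes to mind) Cut C7–C8 and C10=C20. A preformed chiral ring A keto ester is condensed with the aryl aldehyde. An intramolecular Friedel–Crafts acylation then closes ring B to diketo ester A1, and the lactone is made last.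
- The aldol has to choose C10 over the less hindered C2.
- A1 carries oxygen on C7 instead of C6. C6 must therefore be oxidised, lactonised, and C7 reduced and dehydrated, which is four or five redox steps on a base-sensitive core.
- C5 is set by a separate conjugate addition.
- The chosen plan buys the C6 oxygen and the lactone in one condensation and sets C4/C5 in the ring-forming event.

**Alternative 2:** Cut C9–C20 and reconnect C9–C10 (biomimetic). Podocarpic acid A2 supplies C4, C5, C19 and O12. Its C20 methyl group is functionalised to mesylate A3, whose ionisation triggers a Wagner–Meerwein 1,2-aryl shift to the icetexane cation.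
- The plan needs a remote C–H functionalisation of an unactivated methyl group.
- The C10 cation can lose a proton in three directions.
- C1, C6, C7, C11, C13 (alkylation) and C14 all still have to be functionalised afterwards.
- Most of the route would be late oxidations in the presence of each other. The chosen plan installs every heteroatom with its carbon fragment.

**Alternative 3:** Cut C4–C5 and O–C19. The lactone plus ring B is the formal [8+2] adduct of a tropone and a ketene. Acid A4 would be converted into ketene A5, which adds across O6/C5 of its own quinone-fused tropone.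
- The retron is perfect, but A4 needs ring B to be built first, by ring expansion and two oxidation-level adjustments. That is about ten steps before the key event.
- A4 is also an electrophile at C7 and C20.
- Allylic strain places the C1 silyloxy group anti to the forming C4–C5 bond. This is the 1-epi relationship, so C1 would have to be inverted next to a quinone.
- The chosen plan is shorter and sets C1 last, by the favoured axial hydride attack.

Key step: step 8

Assumption: the sense of induction of the oxazaborolidinone in step 6 is taken to be that shown with simple aryl aldehydes (S-tryptophan series gives the R carbinol). If it is opposite, the R-tryptophan catalyst is used.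

## Steps

Step 1
Reactants: 1 1,2,4-trimethoxybenzene; 2 acetone
Product: 4 2-(2,3,6-trimethoxyphenyl)propan-2-ol, via aryllithium 3 (not isolated)
Conditions: n-BuLi, THF, 0 °C; then 2, −78 °C to rt; H2O
Reagents that add atoms: none
Why: Directed ortho metalation; the position flanked by two methoxy groups (future C13) is the most acidic, and the aryllithium adds to the ketone.

Step 2
Reactants: 4 2-(2,3,6-trimethoxyphenyl)propan-2-ol
Product: 5 2-isopropyl-1,3,4-trimethoxybenzene
Conditions: Et3SiH, CF3CO2H, CH2Cl2, 0 °C
Reagents that add atoms: none
Why: Ionic hydrogenation; the tertiary benzylic cation of an electron-rich arene forms readily and is trapped by the silane.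

Step 3
Reactants: 5 2-isopropyl-1,3,4-trimethoxybenzene; 6 dichloromethyl methyl ether
Product: 7 3-isopropyl-2,4,5-trimethoxybenzaldehyde
Conditions: TiCl4, CH2Cl2, −20 °C; H2O
Reagents that add atoms: water, O
Why: Rieche formylation; substitution should go to C8, which is ortho to O14 and para to O12, as in the parent 1,2,4-trioxygenated arene.

Step 4
Reactants: 7 3-isopropyl-2,4,5-trimethoxybenzaldehyde; 8 3-methylfuran-2(5H)-one
Product: 11 (Z)-5-[(3-isopropyl-2,4,5-trimethoxyphenyl)methylidene]-3-methylfuran-2(5H)-one, via silyloxyfuran 9 (not isolated), via aldol silyl ether 10 (not isolated)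
Conditions: TBSOTf, i-Pr2NEt, CH2Cl2, rt; then DBU, rt
Reagents that add atoms: none
Why: Vinylogous Mukaiyama aldol reaction at the γ carbon of the in situ silyloxyfuran, followed by E1cB loss of silanolate; the thermodynamic Z ylidenebutenolide is expected.

Step 5
Reactants: 11 the Z ylidenebutenolide; 6 dichloromethyl methyl ether
Product: 12 4-isopropyl-3,5,6-trimethoxy-2-{(Z)-[4-methyl-5-oxofuran-2(5H)-ylidene]methyl}benzaldehyde
Conditions: TiCl4, CH2Cl2, 0 °C to rt; H2O
Reagents that add atoms: water, O
Why: Rieche formylation at C9, the only free arene position, which is activated by the ortho O11 and the para isopropyl group; the lactone is inert to TiCl4.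

Step 6
Reactants: 12 the aldehyde; 13 2-(trimethylsilyloxy)buta-1,3-diene
Product: 15 (R)-β-hydroxy vinyl ketone (12 in which CHO has become (1R)-CH(OH)CH2C(=O)CH=CH2), via trimethylsilyl ether 14 (not isolated)
Conditions: N-tosyl-(S)-tryptophan-derived B-butyl-1,3,2-oxazaborolidin-5-one (20 mol %), EtCN, −78 °C; then 1 M HCl, THF, 0 °C
Reagents that add atoms: none
Why: Catalytic enantioselective Mukaiyama aldol reaction of a methyl ketone silyl enol ether; the boron Lewis acid binds the most basic carbonyl (the aldehyde) and shields one face, which sets C20 as R.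

Step 7
Reactants: 15 the (R)-β-hydroxy vinyl ketone
Product: 16 (20R)-bis-silyl compound: aryl–CH(OTBS)–CH=C(OTBS)–CH=CH2 with a Z enol silane and a Z ylidenebutenolide
Conditions: TBSOTf (2.5 equiv), Et3N, CH2Cl2, −78 to 0 °C
Reagents that add atoms: tert-butyldimethylsilyl triflate, CC(C)(C)[Si](C)(C)OS(=O)(=O)C(F)(F)F
Why: O-silylation and soft enolisation in one operation; only C10 carries enolisable hydrogen, and the Z enol silane (OSi cis to C20) is the usual outcome, which places C20 on the outside of the s-cis diene.

Step 8
Reactants: 16 the (20R)-bis-silyl compound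
Product: 18 (4S,5R,10S,20R)-tetracyclic adduct (C1(OTBS)=C2 enol silane, C20–OTBS, enol lactone C6=C7 intact), via E isomer 17 (not isolated)
Conditions: DABCO (20 mol %), BHT, toluene (0.005 M), sealed tube, 140 °C
Reagents that add atoms: none
Why: This is a type 1 intramolecular Diels–Alder reaction of normal electron demand between a 2-silyloxydiene and the ring alkene C4=C5 of an α-methyl-γ-ylidenebutenolide, and the closest known reactions are thermal cycloadditions of substituted γ-ylidenebutenolides (which react at the ring alkene) and butenolide IMDA reactions. DABCO adds reversibly to C7 (1,6-addition gives an aromatic 2-oxidofuran), so 16 and 17 interconvert, and only 17, with the aryl group cis to C5, can place the diene over C4=C5 (Curtin–Hammett funnel). The C10–C5 bond joins the largest diene HOMO coefficient (C10, β to OSi) to the largest LUMO coefficient (C5, β to C19=O) and closes ring B as the seven-membered tether ring, while the C3–C4 bond closes ring A as the new cyclohexene. C4 and C5 follow from suprafacial addition to a cyclic alkene, so C18 and H5 end up cis, which is the cis-fused lactone of the target. The absolute sense comes from C20: its hydrogen has to face O1 of the Z enol silane (allylic 1,3-strain) and also the O11 methoxy group, which is possible only in the transition state with the lactone exo on one butenolide face, where OTBS points into free space. On this model the R centre leads to 4S,5R (and 10S). The selectivity needed is reaction at C4=C5 rather than at C6=C7 (a spiro-indane mode); both modes freeze the same three rotors (C8–C7, C9–C20, C20–C10), but the C8–C9–C20 bridge spans the two reacting planes without strain only when C10 lies over C5. Attack on C6=C7 would also build a spiro quaternary carbon beside a hexasubstituted arene and break the aryl–enol ester conjugation.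

Step 9
Reactants: 18 the tetracyclic adduct
Product: 20 (4S,5R)-tetracyclic enone (C1=O, C10=C20, C6=C7, trimethoxyarene), via silyloxy ketone 19 (not isolated)
Conditions: TsOH·H2O (0.2 equiv), THF–H2O 10:1, 45 °C
Reagents that add atoms: none
Why: Hydrolysis of the enol silane, then β-elimination of the benzylic silyloxy group (E1 assisted by the electron-rich arene, or E1cB through the C1 enol); C10 and C20 become sp2, and the conjugated enone is the only alkene that can form.

Step 10
Reactants: 20 the tetracyclic enone
Product: 21 (1R,4S,5R)-allylic alcohol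
Conditions: NaBH4, CeCl3·7H2O, MeOH–CH2Cl2, −78 °C
Reagents that add atoms: none
Why: Luche reduction; 1,2-attack should come from the α face (the side of H5), because C6 and the fold of ring B cover the β face, which gives the equatorial 1β-alcohol (C1 = R).

Step 11
Reactants: 21 the allylic alcohol
Product: 22 12-O-methyl ether of the target (11,14-quinone)
Conditions: (NH4)2Ce(NO3)6 (2.5 equiv), MeCN–H2O 2:1, 0 °C
Reagents that add atoms: water, O
Why: Oxidative demethylation of a 1,4-dimethoxyarene by tetravalent cerium; the para pair O11/O14 is lost and O12 stays as a vinylogous ester.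

Step 12
Reactants: 22 the methoxyquinone
Product: 23 the target
Conditions: BCl3 (3 equiv), CH2Cl2, −78 °C; pH 7 buffer
Reagents that add atoms: none
Why: Chelation-assisted ether cleavage; boron bridges O11 and O12, and chloride removes the methyl group of the only remaining methyl ether; the C1 alcohol is held as a borate, and its ionisation is disfavoured by the quinone-conjugated alkene.

## Compound list

1 | 1,2,4-trimethoxybenzene | COc1ccc(OC)c(OC)c1 | starting material
2 | acetone | CC(C)=O | starting material
3 | 3-lithio-1,2,4-trimethoxybenzene | [Li]c1c(OC)ccc(OC)c1OC | intermediate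
4 | 2-(2,3,6-trimethoxyphenyl)propan-2-ol | COc1ccc(OC)c(C(C)(C)O)c1OC | intermediate
5 | 2-isopropyl-1,3,4-trimethoxybenzene | COc1ccc(OC)c(C(C)C)c1OC | intermediate
6 | dichloromethyl methyl ether | COC(Cl)Cl | starting material
7 | 3-isopropyl-2,4,5-trimethoxybenzaldehyde | COc1cc(C=O)c(OC)c(C(C)C)c1OC | intermediate
8 | 3-methylfuran-2(5H)-one | CC1=CCOC1=O | starting material
9 | tert-butyldimethyl[(3-methylfuran-2-yl)oxy]silane | Cc1ccoc1O[Si](C)(C)C(C)(C)C | intermediate
10 | vinylogous aldol silyl ether (racemic diastereomer mixture) | CC1=CC(OC1=O)C(O[Si](C)(C)C(C)(C)C)c1cc(OC)c(OC)c(C(C)C)c1OC | intermediate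
11 | (Z)-5-[(3-isopropyl-2,4,5-trimethoxyphenyl)methylidene]-3-methylfuran-2(5H)-one | CC1=C/C(=C/c2cc(OC)c(OC)c(C(C)C)c2OC)OC1=O | intermediate
12 | 4-isopropyl-3,5,6-trimethoxy-2-{(Z)-[4-methyl-5-oxofuran-2(5H)-ylidene]methyl}benzaldehyde | CC1=C/C(=C/c2c(C=O)c(OC)c(OC)c(C(C)C)c2OC)OC1=O | intermediate
13 | 2-(trimethylsilyloxy)buta-1,3-diene | C=CC(=C)O[Si](C)(C)C | starting material
14 | (R)-aldol trimethylsilyl ether | C=CC(=O)C[C@@H](O[Si](C)(C)C)c1c(OC)c(OC)c(C(C)C)c(OC)c1/C=C1/C=C(C)C(=O)O1 | intermediate
15 | (R)-β-hydroxy vinyl ketone | C=CC(=O)C[C@@H](O)c1c(OC)c(OC)c(C(C)C)c(OC)c1/C=C1/C=C(C)C(=O)O1 | intermediate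
16 | (20R)-bis-TBS Z-dienol ether, Z ylidenebutenolide | C=C/C(O[Si](C)(C)C(C)(C)C)=C/[C@@H](O[Si](C)(C)C(C)(C)C)c1c(OC)c(OC)c(C(C)C)c(OC)c1/C=C1/C=C(C)C(=O)O1 | intermediate
17 | (20R)-bis-TBS Z-dienol ether, E ylidenebutenolide | C=C/C(O[Si](C)(C)C(C)(C)C)=C/[C@@H](O[Si](C)(C)C(C)(C)C)c1c(OC)c(OC)c(C(C)C)c(OC)c1\C=C1/C=C(C)C(=O)O1 | intermediate
18 | (4S,5R,10S,20R)-Diels–Alder adduct | COc1c(C(C)C)c(OC)c(OC)c2c1C=C1OC(=O)[C@@]3(C)CC=C(O[Si](C)(C)C(C)(C)C)[C@H]([C@H]2O[Si](C)(C)C(C)(C)C)[C@@H]13 | intermediate
19 | (4S,5R,10S,20R)-20-silyloxy 1-ketone | COc1c(C(C)C)c(OC)c(OC)c2c1C=C1OC(=O)[C@@]3(C)CCC(=O)[C@H]([C@H]2O[Si](C)(C)C(C)(C)C)[C@@H]13 | intermediate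
20 | (4S,5R)-tetracyclic enone | COc1c(C(C)C)c(OC)c(OC)c2c1C=C1OC(=O)[C@@]3(C)CCC(=O)C(=C2)[C@@H]13 | intermediate
21 | (1R,4S,5R)-allylic alcohol | COc1c(C(C)C)c(OC)c(OC)c2c1C=C1OC(=O)[C@@]3(C)CC[C@@H](O)C(=C2)[C@@H]13 | intermediate
22 | 12-O-methyl ether of the target | CC(C)C1=C(OC)C(=O)C2=C(C=C3OC(=O)[C@@]4(C)CC[C@@H](O)C(=C2)[C@@H]34)C1=O | intermediate
23 | target | CC(C)C1=C(O)C(=O)C2=C(C=C3OC(=O)[C@@]4(C)CC[C@@H](O)C(=C2)[C@@H]34)C1=O | target

## Step count and least certain steps

Total step count: 12. Longest linear sequence: 12 (steps 1–12; 2, 6, 8 and 13 are bought).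

**Step 8 (key step).** Two things are most likely to go wrong.
- The diene may add to the exocyclic C6=C7 bond, which is reachable from both geometric isomers and forms a five-membered tether ring.
- Too little of the E isomer may be populated, so that thermal decay of the dienol silane wins.

The fallback sets out from 7 and comes back at 20. It builds ring A first and closes ring B by condensation.
- Ohira–Bestmann homologation of 7 gives the aryl alkyne F1.
- Separately, ethyl 2-formylpropanoate and methyl vinyl ketone are joined by a cinchona-thiourea catalysed Michael addition to the keto aldehyde F2.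
- F2 is closed by aldol condensation to the enone ester F3, and F3 is saponified to the enone acid F4.
- The dimethylaluminium acetylide of F1 (n-BuLi, Me2AlCl), held by the carboxylate of F4, adds 1,4 to give the alkynyl keto acid F5.
- AgNO3-catalysed 5-exo-dig lactonisation gives the Z enol lactone ketone F6, and Rieche formylation gives the aldehyde F7.
- Sensitised irradiation (thioxanthone, 405 nm) populates the E aldehyde F8, which TsOH closes by intramolecular aldol condensation to 20.

**Step 6.** Facial selectivity may be poor, because the aldehyde is flanked by two ortho groups and may bind the catalyst in more than one geometry. The fallback sets out from 12 and comes back at 15 by resolution. A BF3·OEt2-promoted aldol reaction with 13 gives the racemic alcohol F11. Acetylation gives the racemic acetate F12. Lipase-catalysed hydrolysis then releases 15 from the fast-reacting R acetate and leaves the S acetate F13 behind.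

**Step 5.** The hindered, only singly activated C9 may react sluggishly, or the electrophile may attack the enol ester carbon C7. The fallback sets out from 7 and comes back at 12. The carbon is placed by cross-coupling instead of electrophilic substitution. Bromination (NBS) gives the bromo aldehyde F9. Condensation with 8 as in step 4 gives the bromo butenolide F10. Reductive carbonylation (Pd(OAc)2, di(1-adamantyl)-n-butylphosphine, CO/H2, TMEDA) then gives 12.

**Step 12.** The vinylogous anhydride (lactone acyl–oxygen cleavage) may be opened by chloride, or on work-up, while boron is bound to the quinone. The fallback sets out from 22 and comes back at 23. The ether is cleaved at the hydroquinone level, where the lactone is an ordinary aryl-conjugated enol ester. Na2S2O4 gives the hydroquinone F14. BCl3 cleaves the methyl ether flanked by a free phenol through a cyclic borate, which gives the triol F15. Air oxidation on work-up then gives 23.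

## Further compounds

F1 | step 8 | 1-ethynyl-3-isopropyl-2,4,5-trimethoxybenzene | C#Cc1cc(OC)c(OC)c(C(C)C)c1OC
F2 | step 8 | ethyl (S)-2-formyl-2-methyl-5-oxohexanoate | CCOC(=O)[C@](C)(C=O)CCC(C)=O
F3 | step 8 | ethyl (S)-1-methyl-4-oxocyclohex-2-ene-1-carboxylate | CCOC(=O)[C@@]1(C)CCC(=O)C=C1
F4 | step 8 | (S)-1-methyl-4-oxocyclohex-2-ene-1-carboxylic acid | OC(=O)[C@@]1(C)CCC(=O)C=C1
F5 | step 8 | (1S,2S)-2-(arylethynyl)-1-methyl-4-oxocyclohexane-1-carboxylic acid | OC(=O)[C@@]1(C)CCC(=O)C[C@H]1C#Cc1cc(OC)c(OC)c(C(C)C)c1OC
F6 | step 8 | cis-fused Z arylidene lactone ketone | COc1cc(/C=C2\OC(=O)[C@@]3(C)CCC(=O)C[C@@H]23)c(OC)c(C(C)C)c1OC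
F7 | step 8 | C9-formyl Z arylidene lactone ketone | COc1c(C=O)c(/C=C2\OC(=O)[C@@]3(C)CCC(=O)C[C@@H]23)c(OC)c(C(C)C)c1OC
F8 | step 8 | C9-formyl E arylidene lactone ketone | COc1c(C=O)c(/C=C2/OC(=O)[C@@]3(C)CCC(=O)C[C@@H]23)c(OC)c(C(C)C)c1OC
F9 | step 5 | 2-bromo-5-isopropyl-3,4,6-trimethoxybenzaldehyde | COc1c(Br)c(C=O)c(OC)c(C(C)C)c1OC
F10 | step 5 | (Z)-5-[(2-bromo-5-isopropyl-3,4,6-trimethoxyphenyl)methylidene]-3-methylfuran-2(5H)-one | CC1=C/C(=C/c2c(Br)c(OC)c(OC)c(C(C)C)c2OC)OC1=O
F11 | step 6 | racemic β-hydroxy vinyl ketone | C=CC(=O)CC(O)c1c(OC)c(OC)c(C(C)C)c(OC)c1/C=C1/C=C(C)C(=O)O1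
F12 | step 6 | racemic β-acetoxy vinyl ketone | C=CC(=O)CC(OC(C)=O)c1c(OC)c(OC)c(C(C)C)c(OC)c1/C=C1/C=C(C)C(=O)O1
F13 | step 6 | (S)-β-acetoxy vinyl ketone | C=CC(=O)C[C@H](OC(C)=O)c1c(OC)c(OC)c(C(C)C)c(OC)c1/C=C1/C=C(C)C(=O)O1
F14 | step 12 | 11,14-hydroquinone of 22 | COc1c(O)c2c(c(O)c1C(C)C)C=C1OC(=O)[C@@]3(C)CC[C@@H](O)C(=C2)[C@@H]13
F15 | step 12 | 11,12,14-triol (hydroquinone of 23) | CC(C)c1c(O)c(O)c2c(c1O)C=C1OC(=O)[C@@]3(C)CC[C@@H](O)C(=C2)[C@@H]13
A1 | alternative 1 | tricyclic 1,7-diketo 19-methyl ester | COC(=O)[C@@]1(C)CCC(=O)C2=Cc3c(OC)c(OC)c(C(C)C)c(OC)c3C(=O)C[C@@H]12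
A2 | alternative 2 | podocarpic acid | OC(=O)[C@@]1(C)CCC[C@]2(C)c3cc(O)ccc3CC[C@@H]12
A3 | alternative 2 | methyl 13-isopropyl-12-methoxy-20-mesyloxypodocarpa-8,11,13-trien-19-oate | COC(=O)[C@@]1(C)CCC[C@]2(COS(C)(=O)=O)c3cc(OC)c(C(C)C)cc3CC[C@@H]12
A4 | alternative 3 | quinone-fused tropone acid (C4 epimers) | COC1=C(C(C)C)C(=O)C2=CC(=O)C=C([C@H](O[Si](C)(C)C(C)(C)C)CCC(C)C(O)=O)C=C2C1=O
A5 | alternative 3 | derived methyl alkyl ketene | COC1=C(C(C)C)C(=O)C2=CC(=O)C=C([C@H](O[Si](C)(C)C(C)(C)C)CCC(C)=C=O)C=C2C1=O
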